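**Plan**

1. Retrosynthesis: the three outer phenols come from anisyl methyl ethers. The two ArCH2 groups on the central ring are traced back to diaryl ketones, and the resulting 4,6-diaroylresorcinol is the dehydro form of a 4,6-diaroylcyclohexane-1,3-dione.
2. That dione is opened at C1–C2, C1–C6 and C4–C5 of the central ring (C1 carries the arylethyl bridge, C3 and C5 the hydroxyls). This gives an aldehyde, an aroylacetone and an aroylacetate.
3. Enabling feature: C1 with its CH2CH2Ar bridge is the carbonyl carbon and chain of 3-(4-methoxyphenyl)propanal. C2 and C6, each with its benzylic carbon, are the acidic central carbons of two 4-methoxybenzoylacetyl units. C3–OH and C4 come from the acetyl group, C5–OH from the ester carbonyl.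
4. Forward: one flask joins the three pieces and closes the only new ring (Knoevenagel, Michael, Claisen). Dehydrogenation makes it aromatic, ionic hydrogenation turns both C=O into CH2, and BBr3 frees the phenols. The three anisyl rings are bought.
5. Stereochemistry: the target has no stereocentre. The sp3 ring centres made in the ring closure are epimerizable and vanish on aromatization.

Key step: step 1

Remark on the chemistry: the target is a single achiral compound, so no enantioselective step is needed. Compounds 1, 2 and 3 are taken to be commercial.

**Route**

Step 1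
Reactants: 1 3-(4-methoxyphenyl)propanal; 2 1-(4-methoxyphenyl)butane-1,3-dione; 3 methyl 3-(4-methoxyphenyl)-3-oxopropanoate
Product: 6 4,6-bis(4-methoxybenzoyl)-5-[2-(4-methoxyphenyl)ethyl]cyclohexane-1,3-dione (epimer mixture), via alkylidene diketone 4 (not isolated), via Michael adduct 5 (not isolated)
Conditions: 1 (1.05 equiv), piperidine (10 mol%), AcOH (10 mol%), 4 Å MS, THF, 0 °C, slow addition of 2; then 3 (1.0 equiv), rt; then filtered into LDA (4.5 equiv), THF, −78 → 0 °C; aq. HCl
Reagents that add atoms: none
Why: Piperidinium acetate should condense aldehyde 1 at the doubly activated central carbon of 2 to the alkylidene diketone 4 (C1–C2), whose electron-poor β-carbon then takes up the enol of 3 in an amine-catalysed Michael addition (C1–C6) to give 5. Excess LDA converts 5 into a trianion in which the keto ester is held as its enolate and the diketone as its dianion, and the terminal methyl carbanion (C4) attacks the ester carbonyl (C5) in a 6-(enolendo)-exo-trig Claisen closure that forms the only new ring. The closest known reactions are the Knoevenagel–Michael bis-adduct formation of aldehydes with 1,3-dicarbonyls, the Michael–Claisen route to 5-substituted cyclohexane-1,3-diones, and the acylation of 1,3-diketone dianions at the methyl group by β-keto ester monoanions. The three sp3 ring centres of 6 are enolizable and are erased in step 2, so none needs control. The selectivity required is Claisen attack on the ester rather than aldol attack on the neighbouring anisoyl ketone or retro-Michael exchange of partners; both are suppressed because that ketone and both 1,3-dicarbonyl units exist only as enolates under the polyanion conditions, leaving the ester as the sole electrophile within reach of C4. The 1:1:1 joining of the components rests on the order of addition, 2 being consumed by a slight excess of 1 before 3 enters the flask.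

Step 2
Reactants: 6 4,6-bis(4-methoxybenzoyl)-5-[2-(4-methoxyphenyl)ethyl]cyclohexane-1,3-dione
Product: 7 {4,6-dihydroxy-2-[2-(4-methoxyphenyl)ethyl]-1,3-phenylene}bis[(4-methoxyphenyl)methanone]
Conditions: DDQ (1.1 equiv), 1,4-dioxane, rt
Reagents that add atoms: none
Why: Quinone-mediated oxidative aromatization of a cyclohexane-1,3-dione to a resorcinol, in which DDQ should abstract hydride from the doubly allylic ring C–H of the bis-enol of 6 and the hydroxy-arenium ion loses a proton, while the anisyl ethers and the saturated bridge are not attacked at room temperature and the diacylated resorcinol is too electron-poor to be oxidized further.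

Step 3
Reactants: 7 {4,6-dihydroxy-2-[2-(4-methoxyphenyl)ethyl]-1,3-phenylene}bis[(4-methoxyphenyl)methanone]
Product: 8 4,6-bis(4-methoxybenzyl)-5-[2-(4-methoxyphenyl)ethyl]benzene-1,3-diol
Conditions: Et3SiH (6 equiv), TFA/CH2Cl2 (1:3), 0 °C → rt
Reagents that add atoms: none
Why: Ionic hydrogenation, in which TFA protonates each diaryl ketone to a cation stabilized by the 4-methoxyphenyl ring and by the ortho and para hydroxyls, triethylsilane delivers hydride, and the benzhydrol ionizes and is reduced again, a known way from hydroxybenzophenones to benzylphenols that leaves aryl ethers and phenols alone.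

Step 4
Reactants: 8 4,6-bis(4-methoxybenzyl)-5-[2-(4-methoxyphenyl)ethyl]benzene-1,3-diol
Product: 9 4,6-bis(4-hydroxybenzyl)-5-[2-(4-hydroxyphenyl)ethyl]benzene-1,3-diol
Conditions: BBr3 (8 equiv), CH2Cl2, −78 °C → rt; then ice-water
Reagents that add atoms: none
Why: Lewis-acid ether cleavage, in which boron tribromide complexes each methoxy oxygen and bromide removes the methyl group by SN2 attack, the free phenols being only borylated and released on aqueous work-up, with no C–C bond at risk at low temperature.

**Compound list**

1 | 3-(4-methoxyphenyl)propanal | COc1ccc(CCC=O)cc1 | starting material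
2 | 1-(4-methoxyphenyl)butane-1,3-dione | COc1ccc(C(=O)CC(C)=O)cc1 | starting material
3 | methyl 3-(4-methoxyphenyl)-3-oxopropanoate | COc1ccc(C(=O)CC(=O)OC)cc1 | starting material
4 | 2-acetyl-1,5-bis(4-methoxyphenyl)pent-2-en-1-one (E/Z mixture) | COc1ccc(CCC=C(C(C)=O)C(=O)c2ccc(OC)cc2)cc1 | intermediate
5 | methyl 4-acetyl-2-(4-methoxybenzoyl)-5-(4-methoxyphenyl)-3-[2-(4-methoxyphenyl)ethyl]-5-oxopentanoate (diastereomer mixture) | COC(=O)C(C(=O)c1ccc(OC)cc1)C(CCc1ccc(OC)cc1)C(C(C)=O)C(=O)c1ccc(OC)cc1 | intermediate
6 | 4,6-bis(4-methoxybenzoyl)-5-[2-(4-methoxyphenyl)ethyl]cyclohexane-1,3-dione (epimer and enol mixture) | O=C1CC(=O)C(C(=O)c2ccc(OC)cc2)C(CCc2ccc(OC)cc2)C1C(=O)c1ccc(OC)cc1 | intermediate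
7 | {4,6-dihydroxy-2-[2-(4-methoxyphenyl)ethyl]-1,3-phenylene}bis[(4-methoxyphenyl)methanone] | COc1ccc(CCc2c(C(=O)c3ccc(OC)cc3)c(O)cc(O)c2C(=O)c2ccc(OC)cc2)cc1 | intermediate
8 | 4,6-bis(4-methoxybenzyl)-5-[2-(4-methoxyphenyl)ethyl]benzene-1,3-diol | COc1ccc(CCc2c(Cc3ccc(OC)cc3)c(O)cc(O)c2Cc2ccc(OC)cc2)cc1 | intermediate
9 | 4,6-bis(4-hydroxybenzyl)-5-[2-(4-hydroxyphenyl)ethyl]benzene-1,3-diol (CNP0326726.0) | Oc1ccc(CCc2c(Cc3ccc(O)cc3)c(O)cc(O)c2Cc2ccc(O)cc2)cc1 | target

**Step count and risks**

Total steps: 4. Longest linear sequence: 4 steps (all three starting materials enter in step 1).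

Steps most likely to fail:

Step 1. A second molecule of 2 may add to 4 before 3 is present, the mixed adduct 5 may exchange partners by retro-Michael reaction, the double bond of 4 may move out of conjugation, or the polyanion may form incompletely so that ring closure stalls. The fallback assembles the chain in two isolated stages with the acceptor and donor roles swapped. It sets out from 1 and 3: a TiCl4/pyridine-mediated Knoevenagel condensation in THF at 0 °C should give the more robust alkylidene keto ester methyl 2-(4-methoxybenzoyl)-5-(4-methoxyphenyl)pent-2-enoate F1. Conjugate addition of 2 to F1 with catalytic DBU in THF at 0 °C should then give 5, now isolated and purified. Treating 5 with LDA (4.5 equiv) in THF at −78 → 0 °C closes the ring, and the route is rejoined at 6.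

Step 3. The doubly ortho-substituted, hydrogen-bonded ketones may stop at the benzhydrol stage, the stabilized diarylmethyl cations may alkylate the electron-rich ring of material already reduced, or acid may split a 4-methoxybenzyl group from the resorcinol. The fallback moves the reduction to basic medium. It sets out from 7: ethyl chloroformate and Et3N in THF at 0 °C should give {4,6-bis(4-methoxybenzoyl)-5-[2-(4-methoxyphenyl)ethyl]-1,3-phenylene} diethyl biscarbonate F2. NaBH4 in THF/water at 0 °C → rt then reduces each ketone, the neighbouring carbonate migrates to the benzylic oxygen and is expelled to an o-quinone methide, and a second hydride gives the methylene. The route is rejoined at 8.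

Step 2. Hydride abstraction at the congested ring C–H may be slow, so that DDQ instead attacks the benzylic position of the 4-methoxyphenethyl chain or forms adducts with the enol. The fallback replaces dehydrogenation by halogenation and dehydrohalogenation. It sets out from 6: bromine (1.0 equiv) in DMF at 0 °C should brominate the enolized carbon between the two ring carbonyls, far faster than the anisyl rings, and give 2-bromo-4,6-bis(4-methoxybenzoyl)-5-[2-(4-methoxyphenyl)ethyl]cyclohexane-1,3-dione F3. On warming to about 60 °C the bis-enol of F3 should lose hydrogen bromide by 1,4-elimination across the ring, and the route is rejoined at 7.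

**Further compounds**

F1 | step 1 | methyl 2-(4-methoxybenzoyl)-5-(4-methoxyphenyl)pent-2-enoate (E/Z mixture) | COC(=O)C(=CCCc1ccc(OC)cc1)C(=O)c1ccc(OC)cc1
F2 | step 3 | {4,6-bis(4-methoxybenzoyl)-5-[2-(4-methoxyphenyl)ethyl]-1,3-phenylene} diethyl biscarbonate | CCOC(=O)Oc1cc(OC(=O)OCC)c(C(=O)c2ccc(OC)cc2)c(CCc2ccc(OC)cc2)c1C(=O)c1ccc(OC)cc1
F3 | step 2 | 2-bromo-4,6-bis(4-methoxybenzoyl)-5-[2-(4-methoxyphenyl)ethyl]cyclohexane-1,3-dione | O=C1C(Br)C(=O)C(C(=O)c2ccc(OC)cc2)C(CCc2ccc(OC)cc2)C1C(=O)c1ccc(OC)cc1
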